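(The numbers belong to no real substance; what happens was integrated by code.)

Every set-up is isothermal; green, grey and ochre end at 2.0 h, and the teal tank, read at steady state, has that same span as its mean residence time.

all flasks: free catalyst 20 µM
- teal: substrate 0.010 M; coupling partner 0.0150 M; one stirred flow tank at steady state, fed with the mixture as stated, mean residence time 2.0 h
- green: substrate 0.010 M; coupling partner 0.0150 M; a closed flask charged with all of it at once and left for 2.0 h; time 2.0 h
- grey: substrate 0.010 M; coupling partner 0.0150 M (fed, over 2.00 h); a stirred flask in which coupling partner is dosed at a steady rate over 2.00 h without added volume, worked up at 2.0 h; time 2.0 h
- ochre: substrate 0.010 M (fed, over 2.00 h); coupling partner 0.0150 M; all but substrate at the start; substrate goes in evenly over 2.00 h, the run ends at 2.0 h; time 2.0 h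

    coupling partner + catalyst intermediate A → catalyst intermediate B (k1 = 150 /M/s)
    2 free catalyst ⇌ resting dimer, settled at all times (K2 = 1.2 × 10⁵ /M)
    substrate + free catalyst → catalyst intermediate A (k3 = 160 /M/s)
    catalyst intermediate B → free catalyst + target (k4 = 2.1 /s)
    coupling partner + target → over-reaction product B (k5 = 0.039 /M/s)
    target → over-reaction product A (k6 = 8.8 × 10⁻⁷ /s)

- a step written with two of one species runs at k times the square of its concentration and takes two of it each time
- the stated concentrations are those of everything mixed, before any reaction; amounts are the same in each set-up
- the feed brings no volume worth counting
- the share counts what is present at the end, not what went on to other products
- run time (green): 2.0 h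

- the set-up with the highest share of target in all that became target or over-reaction product B, at the outlet or at the end ("none" if the first two lie within 2 percentage points) (teal / green / grey / ochre / none)
- share of target in all that became target or over-reaction product B, at the outlet or at the end, teal
- share of target in all that became target or over-reaction product B, at the outlet or at the end, green
- share of target in all that became target or over-reaction product B, at the outlet or at the end, grey
- share of target in all that became target or over-reaction product B, at the outlet or at the end, ochre

My own reckoning, made for grey:

1. Write G for target plus over-reaction product B. The loss of target to over-reaction product A has a half-life of 9.1 d, long against the run, so I drop it.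

2. First extreme: coupling partner goes in so slowly that the catalyst charged waits as catalyst intermediate A (its resting state). Target then forms at the coupling constant times catalyst times partner, and it is destroyed at the over-reaction constant times target times partner. The partner concentration cancels. This leaves the crossover concentration P*, the target level at which destruction equals formation: P* = 150 /M/s × 20 µM / 0.039 /M/s = 0.0769 M.

3. That is higher than the substrate charge, so each target made costs P/P* of a target, where P is the target present. Summing over the run gives a share of 1 − G/(2P*), which is 93.5% at G = 0.010 M.

4. Second extreme: substrate and partner are both used up. Each target takes one partner and each over-reaction product B takes a second, so the share is 50.0%.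

5. Grey starts near the first extreme and moves towards the second as surplus partner arrives, so I commit to a share between those two. Green has the full partner charge from the start, and target's half-life against it is 0.33 h, short against the run, so green should stand nearer the second.

The forecast gave teal 58.4%, green 57%, grey 77% and ochre 55%, with grey best: “Dosing the coupling partner keeps it scarce until the substrate is nearly gone”.

The simulation gives teal 58.3%, green 56.3%, grey 78.7% and ochre 52.9%, so grey is best.

With the slow dosing of coupling partner taken away, grey falls from 78.7% to 56.3%, so that dosing is part of grey's lead. With the wearing away of coupling partner taken away, ochre falls from 52.9% to 26.3%, so that wearing away is the main reason for ochre's share. At 1.00 h, grey holds 69.3% of its catalyst as catalyst intermediate A, and 1 − G/(2P*) gives 95.9% against a reading of 94.9%. The grey neighbour dosed with 0.0060 M of coupling partner ends with 91.3% of its catalyst in that form, and the same P* gives 96.4%, where that flask reads 96.2%.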